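## Analysis of the target

The target 21 is a furofuran lignan. Two tetrahydrofuran rings (ring A: C7–O–C9'–C8'–C8; ring B: C7'–O–C9–C8–C8') share the C8–C8' bond and form a cis-fused 3,7-dioxabicyclo[3.3.0]octane. In bicycle numbering C2 = C7, C1 = C8, C5 = C8' and C6 = C7'. There are four contiguous stereocentres, 7S, 8R, 8'R, 7'S. The ring-fusion hydrogens are cis, and each aryl group is exo, meaning on the convex face and cis to the hydrogen of the neighbouring ring-fusion carbon. C7 carries a 3-hydroxy-4,5-dimethoxyphenyl group and C7' a 3,4,5-trimethoxyphenyl group, so the molecule is C2-symmetric except for one O-methyl group. The sensitive sites are the two benzylic C–O bonds (C7–O and C7'–O), which ionise under acid with loss of the exo configuration and can be hydrogenolysed, and the free phenol. The synthesis is hard for three reasons: four stereocentres must be set in one absolute sense; each aryl group is bound through the carbon meta to two oxygens and para to the third, which electrophilic substitution of the parent arene does not reach; and one free phenol distinguishes two otherwise identical halves. The strategy rests on this feature: without the C7–aryl and C7'–aryl bonds, what remains is a C2-symmetric bis-lactol of the same bicycle, and its cup shape exposes the convex face of C7 and C7', which is the face the aryl groups occupy.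

## Retrosynthetic reasoning

21 ⇒ 20. The O–CH3 bond of the one methoxy group that makes the two rings different is cut first. The precursor, bisphenol 20, is C2-symmetric and its two phenols are exchanged by the axis, so methylation of either gives 21 and no regiochemical question arises. The forward reaction only has to stop after one methylation, which is handled by stoichiometry and recycling.

20 ⇒ 19. The two phenols are masked as benzyl ethers. A free phenol would bind the Lewis acid of the key step and could attack an oxocarbenium ion through oxygen or through its ortho and para carbons. A benzyl ether is electronically close to a methyl ether, so the aryl donor behaves like a trialkoxyphenyl group. The forward hydrogenolysis must spare the benzylic C7–O and C7'–O bonds.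

19 ⇒ 9 + two 15 (key disconnection). The bonds C7–C1(aryl) and C7'–C1(aryl) are cut. Cutting here, rather than at ring C–O bonds or at C8–C8', removes both aryl groups at once. The core 9 that remains is small and symmetric and already holds both rings and both ring-fusion stereocentres, so C7 and C7' can be set under substrate control. The synthon at C7 is a cyclic oxocarbenium ion, which a lactol acetate provides. The aryl synthon is nucleophilic at the carbon that bears boron in 15, which fixes the point of attachment. The forward reaction has to ionise both acetates in turn and transfer the aryl group from boron to carbon on the convex face each time.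

15 ⇒ 14 ⇒ 12 ⇒ 11 ⇒ 10. The C–B bond is traced to a C–H bond. Iridium-catalysed borylation is governed by sterics, and C5 is the only unhindered position of a 1,2,3-trioxygenated benzene. The benzyl ether cannot be present at that stage: the unsubstituted phenyl ring of a benzyl group has three unhindered C–H bonds and would be borylated in competition. The borylation is therefore run on silyl ether 11 (from phenol 10). The silyl group of 12 is then exchanged for benzyl (14) before the boronate ester is turned into trifluoroborate 15.

9 ⇒ 8 ⇒ 6. The acetate C–O bonds lead back to bis-lactol 8, which is the closed form of dialdehyde 7. The two aldehyde carbons are traced to alkenes, so 7 comes from oxidative cleavage of both C=C bonds of diol 6. The aldehydes stay masked until they are needed, and the hydroxymethyl groups that close the rings are already free. Only the (2R,3R) isomer can fold into a cis-fused bis-lactol.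

6 ⇒ 5 ⇒ 3 ⇒ 1 + 2. Diol 6 comes from hydride reduction of the two acyl groups of bis-imide 5. Bis-imide 5 is cut at its central C2–C3 bond (C8–C8' of the lignan) into two identical enolates 4, so two molecules of imide 3 are joined in the forward sense by oxidative homocoupling. Symmetry is used again: one auxiliary, 1, sets both ring-fusion centres. Enolate 4 is a dienolate, and its γ-carbon must stay out of the coupling. The alkenyl group of acid 2 therefore carries two methyl groups on its far carbon, which make the γ-terminus fully substituted; they leave in the ozonolysis. The coupling has to join the two α-carbons, each on the face opposite the benzyl group of its auxiliary.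

## Alternatives that were turned down

Alternative 1: Baeyer–Villiger route.
- Disconnection: the ring oxygen between C7 and C9' is taken out. This leads back to cyclobutanone A1, in which benzylic C7 is bonded directly to the C9' carbonyl and which is fused to the lactone that already holds C7'.
- Forward key step: a peracid converts A1 into dilactone A2. The benzylic carbon migrates with retention, so the C7 configuration of A1 is carried into the new γ-lactone.
- For: the two different aryl groups are present from the start, so no statistical methylation is needed at the end; on this point it is stronger than the chosen route. The migration is stereospecific and the benzylic carbon is the better migrating group.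
- Against: all four stereocentres must already be correct in A1, a densely substituted bicyclic cyclobutanone with no evident short enantioselective access. Any [2+2] cycloaddition that builds the four-membered ring of A1 would have to control regiochemistry and two faces. A2 also carries carbonyl groups at C9 and C9' that the target lacks, so both lactones must be fully reduced and both ether rings rebuilt, with the benzylic centres exposed again.
- Comparison: the chosen route reaches the correct oxidation level directly (lactol, then C-arylation). In exchange for the statistical last step it gains symmetry: one auxiliary sets C8 and C8', and one operation sets C7 and C7'.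

Alternative 2: double aldol route.
- Disconnection: C7–C8 and C7'–C8', giving succinyl bis-imide A3 and two molecules of aldehyde A4.
- Forward key step: double boron enolisation of A3 and syn-aldol addition to A4 on both sides, giving A5 with all four stereocentres and no ring.
- For: the aldol reaction is very well understood. C7 and C7' would be set by the auxiliary rather than by the shape of a bicycle, so on certainty of the C7 configuration it is stronger than the chosen route. A4 is an ordinary benzaldehyde and no organoboron nucleophile is needed.
- Against: forming a bis-enolate across the succinyl unit of A3 is the weak point, since the second enolisation occurs next to an enolate and the intermediate aldolate can acylate intramolecularly. After the aldol, both imide carbonyls of A5 must be reduced and both tetrahydrofuran rings closed by etherification to the benzylic oxygens, several steps in which the benzylic carbinols must not ionise. A5 is again C2-symmetric, so the same monomethylation is needed.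
- Comparison: the chosen route uses a core in which both rings are already closed, so the key step is followed only by deprotection and methylation.

Alternative 3: biomimetic dimerisation.
- Disconnection: C8–C8' and both C7–O bonds, back to two molecules of monolignol A6.
- Forward key step: an oxidase under air generates the phenoxyl radical of A6, a dirigent protein guides 8–8' coupling, and the coupled intermediate is trapped at C7 and C7' by its two hydroxymethyl groups to give A7.
- For: the whole skeleton and all four stereocentres arise in one step from A6 alone, and the substituent at C5 blocks 8–5 coupling. On step count it is clearly stronger than the chosen route.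
- Against: the absolute configuration depends entirely on a dirigent protein whose natural substrate has no substituent at C5. Whether it accepts and orients A6 with its 5-benzyloxy group is open, and without it the product is racemic. The protein is not a shelf reagent. A7 still needs both para-phenols methylated, debenzylation and the same monomethylation.
- Comparison: the chosen route is longer but sets the absolute configuration with a commercial auxiliary available in both enantiomers, and it does not depend on the substrate tolerance of a protein.

Key step: step 10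

Remark: the sense of induction in step 2 is assumed to follow the usual chelated Z-enolate model of 4-substituted N-acyl oxazolidinones (bond formation opposite the 4-benzyl group). Acid 2 is assumed to be commercially available.

## Route

Step 1
Reactants: 1 (S)-4-benzyl-1,3-oxazolidin-2-one; 2 4-methylpent-3-enoic acid
Product: 3 (S)-4-benzyl-3-(4-methylpent-3-enoyl)-1,3-oxazolidin-2-one
Conditions: 2, PivCl, Et3N, THF, −20 °C; then LiCl, 1, −20 °C → rt
Reagents that add atoms: none
Why: N-acylation of the oxazolidinone through the mixed pivalic anhydride; the LiCl/Et3N conditions are mild, and the trisubstituted β,γ-double bond has little drive to move into conjugation, so it should stay in place.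

Step 2
Reactants: 3 (S)-4-benzyl-3-(4-methylpent-3-enoyl)-1,3-oxazolidin-2-one (2 equiv; two molecules of 3 are joined to each other)
Product: 5 (2R,3R)-1,4-bis[(4S)-4-benzyl-2-oxo-1,3-oxazolidin-3-yl]-2,3-bis(2-methylprop-1-en-1-yl)butane-1,4-dione, via lithium Z-dienolate 4 (not isolated)
Conditions: LDA (1.1 equiv per 3), THF, −78 °C; then TiCl4 (1.0 equiv per 3), −78 °C → rt
Reagents that add atoms: none
Why: Oxidative homocoupling of an N-acyl oxazolidinone enolate, in which two molecules of 3 are dimerised through their α-carbons with net loss of two hydrogens: LDA gives the chelated Z-enolate 4, TiCl4 turns it into a titanium enolate, and two such enolates couple carbon to carbon on warming while tetravalent titanium is reduced to trivalent titanium. Each new centre is set by its own auxiliary, the bond forming on the enolate face opposite the 4-benzyl group, so the matched (2R,3R) dimer should be the main product and is separated from minor diastereomers by chromatography. The two γ-methyl groups make the γ-carbon a fully substituted terminus and steer the coupling to the α-carbons.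

Step 3
Reactants: 5 (2R,3R)-1,4-bis[(4S)-4-benzyl-2-oxo-1,3-oxazolidin-3-yl]-2,3-bis(2-methylprop-1-en-1-yl)butane-1,4-dione
Product: 6 (2R,3R)-2,3-bis(2-methylprop-1-en-1-yl)butane-1,4-diol
Conditions: LiBH4, MeOH (2 equiv), THF, 0 °C → rt
Reagents that add atoms: none
Why: Reductive removal of the auxiliary: LiBH4 attacks the exocyclic imide carbonyl and takes the acyl carbon to the primary alcohol without touching the alkenes or the α-stereocentres; auxiliary 1 is recovered.

Step 4
Reactants: 6 (2R,3R)-2,3-bis(2-methylprop-1-en-1-yl)butane-1,4-diol
Product: 8 (1R,5R)-3,7-dioxabicyclo[3.3.0]octane-2,6-diol (anomer mixture at C2 and C6), via dialdehyde 7 (not isolated)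
Conditions: O3, CH2Cl2/MeOH, NaHCO3, −78 °C; then Me2S, −78 °C → rt
Reagents that add atoms: ozone, [O-][O+]=O
Why: Ozonolysis with reductive work-up cleaves both electron-rich trisubstituted alkenes to dialdehyde 7, and each hydroxymethyl group then adds to the aldehyde on the neighbouring carbon (5-exo-trig hemiacetal formation). The (2R,3R) compound can close only to the cis-fused bicycle, so C1 and C5 are fixed; the lactol carbons form as anomer mixtures that are erased in step 10.

Step 5
Reactants: 8 (1R,5R)-3,7-dioxabicyclo[3.3.0]octane-2,6-diol
Product: 9 (1R,5R)-3,7-dioxabicyclo[3.3.0]octane-2,6-diyl diacetate (anomer mixture)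
Conditions: Ac2O, pyridine, DMAP (cat.), CH2Cl2, 0 °C → rt
Reagents that add atoms: acetic anhydride, CC(=O)OC(C)=O
Why: Standard O-acetylation of lactols with nucleophilic catalysis by DMAP turns both anomeric hydroxyls into leaving groups; the anomer ratio is of no consequence.

Step 6
Reactants: 10 2,3-dimethoxyphenol
Product: 11 tert-butyl(2,3-dimethoxyphenoxy)dimethylsilane
Conditions: TBSCl, imidazole, DMF, rt
Reagents that add atoms: tert-butyldimethylsilyl chloride, CC(C)(C)[Si](C)(C)Cl
Why: Silylation of the phenol; the bulky silyl ether shields C6 in the next step and, unlike a benzyl ether, offers the iridium catalyst no unhindered aryl C–H bonds of its own.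

Step 7
Reactants: 11 tert-butyl(2,3-dimethoxyphenoxy)dimethylsilane
Product: 12 tert-butyl[2,3-dimethoxy-5-(4,4,5,5-tetramethyl-1,3,2-dioxaborolan-2-yl)phenoxy]dimethylsilane
Conditions: B2pin2, [Ir(OMe)(cod)]2 (cat.), 4,4'-di-tert-butyl-2,2'-bipyridine (cat.), THF, 80 °C
Reagents that add atoms: bis(pinacolato)diboron, CC1(C)OB(OC1(C)C)B1OC(C)(C)C(C)(C)O1
Why: Iridium-catalysed aromatic C–H borylation is governed by sterics: C5 is the only ring C–H without an ortho substituent, so boron enters meta to the silyloxy group and para to the central methoxy group, a position electrophilic substitution cannot reach.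

Step 8
Reactants: 12 tert-butyl[2,3-dimethoxy-5-(4,4,5,5-tetramethyl-1,3,2-dioxaborolan-2-yl)phenoxy]dimethylsilane
Product: 14 2-[3-(benzyloxy)-4,5-dimethoxyphenyl]-4,4,5,5-tetramethyl-1,3,2-dioxaborolane, via cesium phenolate 13 (not isolated)
Conditions: CsF, BnBr, DMF, rt
Reagents that add atoms: benzyl bromide, BrCc1ccccc1
Why: Fluoride cleaves the aryl silyl ether to phenolate 13, which is benzylated in the same pot (Williamson ether synthesis); the pinacol boronate tolerates fluoride and mild base at room temperature.

Step 9
Reactants: 14 2-[3-(benzyloxy)-4,5-dimethoxyphenyl]-4,4,5,5-tetramethyl-1,3,2-dioxaborolane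
Product: 15 potassium [3-(benzyloxy)-4,5-dimethoxyphenyl]trifluoroborate
Conditions: KHF2 (excess), MeOH/H2O, rt; crystallisation from acetone/Et2O
Reagents that add atoms: potassium hydrogen difluoride, [K+].F[H-]F
Why: Exchange of the pinacol ester for fluoride with aqueous KHF2 is the standard preparation of potassium aryltrifluoroborates and should give a crystalline, air-stable salt.

Step 10
Reactants: 9 (1R,5R)-3,7-dioxabicyclo[3.3.0]octane-2,6-diyl diacetate; 15 potassium [3-(benzyloxy)-4,5-dimethoxyphenyl]trifluoroborate (about 2.6 equiv)
Product: 19 (1R,2S,5R,6S)-2,6-bis[3-(benzyloxy)-4,5-dimethoxyphenyl]-3,7-dioxabicyclo[3.3.0]octane, via aryldifluoroborane 16 (not isolated), via oxocarbenium ion 17 (not isolated), via monoaryl lactol acetate 18 (not isolated)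
Conditions: BF3·OEt2 (4 equiv), MeCN/CH2Cl2, −40 → 0 °C; aq. NaHCO3
Reagents that add atoms: none
Why: BF3·OEt2 strips fluoride from 15 to give aryldifluoroborane 16 and KBF4; the boron Lewis acid then ionises one lactol acetate of 9 to the cis-fused oxocarbenium ion 17, paired with an acetoxy(aryl)difluoroborate, and the aryl group moves from boron to the cationic carbon through its ipso carbon to give 18, after which the same sequence at the second acetal carbon gives 19. The closest known reaction type is the BF3·OEt2-promoted coupling of potassium aryltrifluoroborates with acetals and lactol acetates to give α-aryl ethers, here run twice on one bicycle. No ring is closed; both tetrahydrofuran rings are already present in 9. The two new stereocentres (C2 and C6 of the bicycle, C7 and C7' of the lignan) are controlled by the substrate: in 17 the carbon next to the cationic centre is a ring-fusion carbon whose CH2 substituent from the other ring lies on the concave face, so the aryl group is delivered to the convex face, cis to the ring-fusion hydrogen, and ends up exo (S at both carbons on the (1R,5R) core). Both anomers of each acetate converge on the same cation, so the anomer mixture in 9 does not matter. The step needs site selectivity within the aryl donor (ipso carbon rather than the ring carbons ortho and para to oxygen) and kinetic control at the benzylic centres; the first is secured by the carbon–boron bond, which places the nucleophilic electron pair on the ipso carbon, and the second by low temperature and by the 3,4,5-trioxygenated ring, which stabilises a benzylic cation only weakly and so slows Lewis-acid epimerisation of the product.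

Step 11
Reactants: 19 (1R,2S,5R,6S)-2,6-bis[3-(benzyloxy)-4,5-dimethoxyphenyl]-3,7-dioxabicyclo[3.3.0]octane
Product: 20 (1R,2S,5R,6S)-2,6-bis(3-hydroxy-4,5-dimethoxyphenyl)-3,7-dioxabicyclo[3.3.0]octane
Conditions: H2 (1 atm), 10% Pd/C, EtOAc, rt
Reagents that add atoms: none
Why: Hydrogenolysis of aryl benzyl ethers over Pd/C; in a neutral aprotic solvent at atmospheric pressure the ring benzylic C–O bonds, which are secondary dialkyl ether bonds and react more slowly, should survive if the reaction is stopped once 19 is consumed.

Step 12
Reactants: 20 (1R,2S,5R,6S)-2,6-bis(3-hydroxy-4,5-dimethoxyphenyl)-3,7-dioxabicyclo[3.3.0]octane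
Product: 21 (1R,2S,5R,6S)-2-(3-hydroxy-4,5-dimethoxyphenyl)-6-(3,4,5-trimethoxyphenyl)-3,7-dioxabicyclo[3.3.0]octane (the target)
Conditions: MeI (0.6 equiv), K2CO3, acetone, rt; recovered 20 recycled
Reagents that add atoms: methyl iodide, CI
Why: Williamson O-methylation of one phenol; the two phenols are exchanged by the C2 axis, so either one leads to the target, and a deficit of MeI keeps double methylation low while unreacted 20 is separated by polarity and recycled.

## Compound list

1 | (S)-4-benzyl-1,3-oxazolidin-2-one | O=C1OC[C@H](Cc2ccccc2)N1 | starting material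
2 | 4-methylpent-3-enoic acid | CC(C)=CCC(=O)O | starting material
3 | (S)-4-benzyl-3-(4-methylpent-3-enoyl)-1,3-oxazolidin-2-one | CC(C)=CCC(=O)N1[C@@H](Cc2ccccc2)COC1=O | intermediate
4 | lithium (Z)-dienolate of 3 | [Li+].CC(C)=C/C=C(\[O-])N1[C@@H](Cc2ccccc2)COC1=O | intermediate (not isolated)
5 | (2R,3R)-1,4-bis[(4S)-4-benzyl-2-oxo-1,3-oxazolidin-3-yl]-2,3-bis(2-methylprop-1-en-1-yl)butane-1,4-dione | O=C1OC[C@H](Cc2ccccc2)N1C(=O)[C@H](C=C(C)C)[C@@H](C=C(C)C)C(=O)N3[C@@H](Cc4ccccc4)COC3=O | intermediate
6 | (2R,3R)-2,3-bis(2-methylprop-1-en-1-yl)butane-1,4-diol | OC[C@H](C=C(C)C)[C@@H](C=C(C)C)CO | intermediate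
7 | (2R,3R)-2,3-bis(hydroxymethyl)butanedial | OC[C@H](C=O)[C@@H](C=O)CO | intermediate (not isolated)
8 | (1R,5R)-3,7-dioxabicyclo[3.3.0]octane-2,6-diol, anomer mixture | OC1OC[C@H]2[C@@H]1COC2O | intermediate
9 | (1R,5R)-3,7-dioxabicyclo[3.3.0]octane-2,6-diyl diacetate, anomer mixture | CC(=O)OC1OC[C@H]2[C@@H]1COC2OC(C)=O | intermediate
10 | 2,3-dimethoxyphenol | COc1cccc(O)c1OC | starting material
11 | tert-butyl(2,3-dimethoxyphenoxy)dimethylsilane | COc1cccc(O[Si](C)(C)C(C)(C)C)c1OC | intermediate
12 | tert-butyl[2,3-dimethoxy-5-(4,4,5,5-tetramethyl-1,3,2-dioxaborolan-2-yl)phenoxy]dimethylsilane | COc1cc(B2OC(C)(C)C(C)(C)O2)cc(O[Si](C)(C)C(C)(C)C)c1OC | intermediate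
13 | cesium 2,3-dimethoxy-5-(4,4,5,5-tetramethyl-1,3,2-dioxaborolan-2-yl)phenolate | [Cs+].COc1cc(B2OC(C)(C)C(C)(C)O2)cc([O-])c1OC | intermediate (not isolated)
14 | 2-[3-(benzyloxy)-4,5-dimethoxyphenyl]-4,4,5,5-tetramethyl-1,3,2-dioxaborolane | COc1cc(B2OC(C)(C)C(C)(C)O2)cc(OCc3ccccc3)c1OC | intermediate
15 | potassium [3-(benzyloxy)-4,5-dimethoxyphenyl]trifluoroborate | COc1cc([B-](F)(F)F)cc(OCc2ccccc2)c1OC.[K+] | intermediate
16 | [3-(benzyloxy)-4,5-dimethoxyphenyl]difluoroborane | COc1cc(B(F)F)cc(OCc2ccccc2)c1OC | intermediate (not isolated)
17 | oxocarbenium ion formed from 9 by loss of one acetate (6-acetoxy-3,7-dioxabicyclo[3.3.0]oct-2-en-3-ium, ring fusion as in 9) | C1=[O+]C[C@H]2[C@@H]1COC2OC(C)=O | intermediate (not isolated)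
18 | (1R,5R,6S)-6-[3-(benzyloxy)-4,5-dimethoxyphenyl]-3,7-dioxabicyclo[3.3.0]octan-2-yl acetate, aryl exo, anomer mixture | COc1cc([C@H]2OC[C@H]3[C@@H]2COC3OC(C)=O)cc(OCc4ccccc4)c1OC | intermediate (not isolated)
19 | (1R,2S,5R,6S)-2,6-bis[3-(benzyloxy)-4,5-dimethoxyphenyl]-3,7-dioxabicyclo[3.3.0]octane (exo,exo) | COc1cc([C@H]2OC[C@H]3[C@@H]2CO[C@@H]3c4cc(OC)c(OC)c(OCc5ccccc5)c4)cc(OCc6ccccc6)c1OC | intermediate
20 | (1R,2S,5R,6S)-2,6-bis(3-hydroxy-4,5-dimethoxyphenyl)-3,7-dioxabicyclo[3.3.0]octane | COc1cc([C@H]2OC[C@H]3[C@@H]2CO[C@@H]3c4cc(OC)c(OC)c(O)c4)cc(O)c1OC | intermediate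
21 | (1R,2S,5R,6S)-2-(3-hydroxy-4,5-dimethoxyphenyl)-6-(3,4,5-trimethoxyphenyl)-3,7-dioxabicyclo[3.3.0]octane | COc1cc([C@H]2OC[C@H]3[C@@H]2CO[C@@H]3c4cc(OC)c(OC)c(OC)c4)cc(O)c1OC | target

## Step count and least certain steps

Total: 12 steps. Longest linear sequence: 8 steps (steps 1–5, 10, 11, 12). The aryl branch (steps 6–9) is 4 steps and joins at step 10.

Step 10 (key step). The aryl transfer may be slow, because the ipso carbon of a 3,4,5-trioxygenated ring is only weakly activated: two alkoxy groups are meta to it and the para methoxy group is twisted out of conjugation. The oxocarbenium ion may then be lost by other paths, namely loss of the ring-fusion proton to an enol ether, capture by fluoride or acetate, or oligomerisation. The boron reagent may also be protodeboronated, after which the free arene attacks through a carbon ortho or para to oxygen and gives the wrong connectivity. Finally, exo selectivity may erode if the Lewis acid ionises the C7–O bond of the product. Fallback (sets out from 8 and from boronate 14 of the aryl branch, returns at 19): oxidise 8 (TEMPO, PhI(OAc)2) to the bis-lactone (1R,5R)-3,7-dioxabicyclo[3.3.0]octane-2,6-dione F1; convert 14 with CuBr2 (copper dibromide) into 1-(benzyloxy)-5-bromo-2,3-dimethoxybenzene F2; exchange bromine for lithium (n-BuLi, −78 °C) and add two equivalents of the aryllithium to F1, which opens both lactones to the diketone (2R,3R)-1,4-bis[3-(benzyloxy)-4,5-dimethoxyphenyl]-2,3-bis(hydroxymethyl)butane-1,4-dione F3; reduce both ketones (NaBH4) to the tetrol (2R,3R)-1,4-bis[3-(benzyloxy)-4,5-dimethoxyphenyl]-2,3-bis(hydroxymethyl)butane-1,4-diol F4; and close both rings by acid-mediated cyclodehydration (camphorsulfonic acid, CH2Cl2), each primary hydroxyl capturing the benzylic cation on the other branch, to give 19. This is the long-known lactone/aryl-metal route to furofurans. The aryl position is again fixed by a carbon–metal bond and C8/C8' come from 8. C7/C7' are set under thermodynamic control, so some exo,endo isomer would have to be separated.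

Step 2. The dimerisation of two molecules of 3 may take another course: coupling through the γ-carbon or through oxygen of the dienolate despite the γ-methyl groups, mismatched pairing to the (2R,3S) diastereomer, or α-chlorination instead of coupling. Fallback (sets out from 1, returns at 8): acylate 1 with pent-4-enoyl chloride (n-BuLi, THF, −78 °C) to (S)-4-benzyl-3-(pent-4-enoyl)-1,3-oxazolidin-2-one F5, whose enolate is simple and not ambident, the kind for which the LDA/TiCl4 homocoupling is established; couple two molecules of it to (2R,3R)-1,4-bis[(4S)-4-benzyl-2-oxo-1,3-oxazolidin-3-yl]-2,3-di(prop-2-en-1-yl)butane-1,4-dione F6; reduce with LiBH4 to (2R,3R)-2,3-di(prop-2-en-1-yl)butane-1,4-diol F7; move both terminal alkenes by one position with a palladium hydride catalyst (Pd(dba)2, P(t-Bu)3, isobutyryl chloride) to (2R,3R)-2,3-di[(E)-prop-1-en-1-yl]butane-1,4-diol F8; ozonolysis of F8 as in step 4 then gives 8. The detour is one step longer and adds the risk of over-migration of the alkenes.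

Step 11. Hydrogenolysis of the benzylic C7–O and C7'–O bonds of the bicycle (ring opening) may run alongside removal of the benzyl groups, or debenzylation may stay incomplete if the reaction is stopped early. Fallback (sets out from 12, returns at 20): run step 8 with allyl bromide in place of benzyl bromide to give 2-[3-(allyloxy)-4,5-dimethoxyphenyl]-4,4,5,5-tetramethyl-1,3,2-dioxaborolane F9; convert it with KHF2 into potassium [3-(allyloxy)-4,5-dimethoxyphenyl]trifluoroborate F10; use F10 in the key step with 9 to give (1R,2S,5R,6S)-2,6-bis[3-(allyloxy)-4,5-dimethoxyphenyl]-3,7-dioxabicyclo[3.3.0]octane F11; and remove the allyl groups with Pd(PPh3)4 (zerovalent palladium) and morpholine to reach 20 without any reductive step.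

Step 12. Double methylation to the bis(trimethoxyphenyl) compound, which cannot be recycled, may compete, and conversion per pass is low because the two phenols react independently. Fallback (sets out from 9, returns at 21): desymmetrise at the arylation instead. Treat 9 with one equivalent of 15 and isolate the monoaryl acetate 18; recovered 9 is reused, and any 19 formed goes on through steps 11 and 12, so nothing is wasted. Arylate 18 under the same conditions with commercial potassium (3,4,5-trimethoxyphenyl)trifluoroborate to give (1R,2S,5R,6S)-2-[3-(benzyloxy)-4,5-dimethoxyphenyl]-6-(3,4,5-trimethoxyphenyl)-3,7-dioxabicyclo[3.3.0]octane F12. Hydrogenolysis of the single benzyl ether of F12 gives 21 directly.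

## Further compounds

F1 | step 10 | (1R,5R)-3,7-dioxabicyclo[3.3.0]octane-2,6-dione | O=C1OC[C@H]2[C@@H]1COC2=O
F2 | step 10 | 1-(benzyloxy)-5-bromo-2,3-dimethoxybenzene | COc1cc(Br)cc(OCc2ccccc2)c1OC
F3 | step 10 | (2R,3R)-1,4-bis[3-(benzyloxy)-4,5-dimethoxyphenyl]-2,3-bis(hydroxymethyl)butane-1,4-dione | COc1cc(C(=O)[C@@H](CO)[C@H](CO)C(=O)c2cc(OC)c(OC)c(OCc3ccccc3)c2)cc(OCc4ccccc4)c1OC
F4 | step 10 | (2R,3R)-1,4-bis[3-(benzyloxy)-4,5-dimethoxyphenyl]-2,3-bis(hydroxymethyl)butane-1,4-diol, carbinol epimers | COc1cc(C(O)[C@@H](CO)[C@H](CO)C(O)c2cc(OC)c(OC)c(OCc3ccccc3)c2)cc(OCc4ccccc4)c1OC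
F5 | step 2 | (S)-4-benzyl-3-(pent-4-enoyl)-1,3-oxazolidin-2-one | C=CCCC(=O)N1[C@@H](Cc2ccccc2)COC1=O
F6 | step 2 | (2R,3R)-1,4-bis[(4S)-4-benzyl-2-oxo-1,3-oxazolidin-3-yl]-2,3-di(prop-2-en-1-yl)butane-1,4-dione | O=C1OC[C@H](Cc2ccccc2)N1C(=O)[C@H](CC=C)[C@@H](CC=C)C(=O)N3[C@@H](Cc4ccccc4)COC3=O
F7 | step 2 | (2R,3R)-2,3-di(prop-2-en-1-yl)butane-1,4-diol | OC[C@H](CC=C)[C@@H](CC=C)CO
F8 | step 2 | (2R,3R)-2,3-di[(E)-prop-1-en-1-yl]butane-1,4-diol | OC[C@H](/C=C/C)[C@@H](/C=C/C)CO
F9 | step 11 | 2-[3-(allyloxy)-4,5-dimethoxyphenyl]-4,4,5,5-tetramethyl-1,3,2-dioxaborolane | COc1cc(B2OC(C)(C)C(C)(C)O2)cc(OCC=C)c1OC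
F10 | step 11 | potassium [3-(allyloxy)-4,5-dimethoxyphenyl]trifluoroborate | COc1cc([B-](F)(F)F)cc(OCC=C)c1OC.[K+]
F11 | step 11 | (1R,2S,5R,6S)-2,6-bis[3-(allyloxy)-4,5-dimethoxyphenyl]-3,7-dioxabicyclo[3.3.0]octane | COc1cc([C@H]2OC[C@H]3[C@@H]2CO[C@@H]3c4cc(OC)c(OC)c(OCC=C)c4)cc(OCC=C)c1OC
F12 | step 12 | (1R,2S,5R,6S)-2-[3-(benzyloxy)-4,5-dimethoxyphenyl]-6-(3,4,5-trimethoxyphenyl)-3,7-dioxabicyclo[3.3.0]octane | COc1cc([C@H]2OC[C@H]3[C@@H]2CO[C@@H]3c4cc(OC)c(OC)c(OC)c4)cc(OCc5ccccc5)c1OC
A1 | alternative 1 | 7-[3-(benzyloxy)-4,5-dimethoxyphenyl]-4-(3,4,5-trimethoxyphenyl)-3-oxabicyclo[3.2.0]heptane-2,6-dione, configured as required for A2 | COc1cc([C@H]2C(=O)[C@H]3[C@@H]2C(=O)O[C@@H]3c4cc(OC)c(OC)c(OC)c4)cc(OCc5ccccc5)c1OC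
A2 | alternative 1 | exo,exo-2-[3-(benzyloxy)-4,5-dimethoxyphenyl]-6-(3,4,5-trimethoxyphenyl)-3,7-dioxabicyclo[3.3.0]octane-4,8-dione | COc1cc([C@H]2OC(=O)[C@H]3[C@@H]2C(=O)O[C@@H]3c4cc(OC)c(OC)c(OC)c4)cc(OCc5ccccc5)c1OC
A3 | alternative 2 | 1,4-bis[(4S)-4-benzyl-2-oxo-1,3-oxazolidin-3-yl]butane-1,4-dione | O=C(CCC(=O)N1[C@@H](Cc2ccccc2)COC1=O)N3[C@@H](Cc4ccccc4)COC3=O
A4 | alternative 2 | 3-(benzyloxy)-4,5-dimethoxybenzaldehyde | COc1cc(C=O)cc(OCc2ccccc2)c1OC
A5 | alternative 2 | C2-symmetric bis-syn-aldol adduct, 1,4-bis[(4S)-4-benzyl-2-oxo-1,3-oxazolidin-3-yl]-2,3-bis{[3-(benzyloxy)-4,5-dimethoxyphenyl](hydroxy)methyl}butane-1,4-dione | COc1cc([C@@H](O)[C@@H](C(=O)N2[C@@H](Cc3ccccc3)COC2=O)[C@H](C(=O)N4[C@@H](Cc5ccccc5)COC4=O)[C@H](O)c6cc(OC)c(OC)c(OCc7ccccc7)c6)cc(OCc8ccccc8)c1OC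
A6 | alternative 3 | (E)-3-[3-(benzyloxy)-4-hydroxy-5-methoxyphenyl]prop-2-en-1-ol | COc1cc(/C=C/CO)cc(OCc2ccccc2)c1O
A7 | alternative 3 | exo,exo-2,6-bis[3-(benzyloxy)-4-hydroxy-5-methoxyphenyl]-3,7-dioxabicyclo[3.3.0]octane | COc1cc([C@H]2OC[C@H]3[C@@H]2CO[C@@H]3c4cc(OC)c(O)c(OCc5ccccc5)c4)cc(OCc6ccccc6)c1O
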